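**Retrosynthetic overview**
- The target is reached by desilylation and by removal of a temporary C4 carbonyl (tosylhydrazone reduction) from (2R)-chroman-4-one 14, which already carries the complete side chain.
- Key disconnection: the C2–C3 bond of ring B (the dihydropyran ring). Diazoketone 13 gives 14 by dirhodium-catalysed carbenoid insertion into the tertiary C2–H bond with retention. Ring A (the orcinol benzene ring) is bought; ring B is the only ring made.
- Enabling feature: ring A holds the acyl carbon C4 and the ether oxygen O1 ortho to each other, so the tertiary, oxygen-activated C2–H bond lies 1,6 to the diazo carbon C3 through C4, C4a, C8a and O1.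
- 13 comes from aryl ether 11, made by Mitsunobu inversion of (S)-alcohol 8 with the 4-O-silylated acetophenone 10.
- 8 comes from (E)-geranylacetone: terminal alkene cleaved to an aldehyde, Still–Gennari (Z)-enoate, enzymatic reduction of the methyl ketone.

Key step: step 9

Remark: (E)-geranylacetone is taken as the isomerically pure commercial E compound, and 1-(2,4-dihydroxy-6-methylphenyl)ethan-1-one and methyl bis(2,2,2-trifluoroethyl)phosphonoacetate are taken as commercial.

Step 1
Reactants: 1 (E)-geranylacetone
Product: 3 (5E)-8-(3,3-dimethyloxiran-2-yl)-6-methyloct-5-en-2-one (racemic epoxide), via terminal bromohydrin 2 (not isolated)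
Conditions: NBS (1.05 equiv), THF/H2O 2:1, 0 °C; then K2CO3, MeOH, rt
Reagents that add atoms: water, O (epoxide oxygen of 3); N-bromosuccinimide, O=C1CCC(=O)N1Br (bromine of 2 only)
Why: Bromohydrin formation in highly aqueous THF should occur at the terminal, most exposed trisubstituted alkene of the polyprenoid chain with water opening the bromonium ion at the tertiary carbon, and carbonate then closes the epoxide by intramolecular Williamson displacement; the new stereocentre is racemic and is destroyed in step 2.

Step 2
Reactants: 3 racemic terminal epoxide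
Product: 4 (4E)-4-methyl-8-oxonon-4-enal
Conditions: H5IO6 (1.2 equiv), THF/H2O, 0 °C to rt
Reagents that add atoms: none
Why: Periodic acid hydrolyses the trisubstituted epoxide to the vicinal diol in situ and cleaves it (Malaprade glycol cleavage) to the aldehyde and acetone without touching the ketone or the remaining E alkene.

Step 3
Reactants: 5 methyl 2-[bis(2,2,2-trifluoroethoxy)phosphoryl]acetate
Product: 6 methyl 2-[bis(2,2,2-trifluoroethoxy)phosphoryl]propanoate (racemic)
Conditions: KOt-Bu (1.0 equiv), THF, 0 °C; MeI, 0 °C to rt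
Reagents that add atoms: iodomethane, CI
Why: C-alkylation of the stabilised phosphonoacetate anion with one equivalent of base and iodomethane is a standard enolate alkylation and gives the α-methyl Still–Gennari reagent, whose stereocentre is lost in step 4.

Step 4
Reactants: 4 (4E)-4-methyl-8-oxonon-4-enal; 6 methyl 2-[bis(2,2,2-trifluoroethoxy)phosphoryl]propanoate
Product: 7 methyl (2Z,6E)-2,6-dimethyl-10-oxoundeca-2,6-dienoate
Conditions: 6 (1.1 equiv), KN(SiMe3)2 (1.0 equiv), 18-crown-6, THF, −78 °C; then 4
Reagents that add atoms: none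
Why: Still–Gennari variant of the Horner–Wadsworth–Emmons olefination: the electron-poor bis(trifluoroethyl) phosphonate under dissociating conditions eliminates from the kinetic adduct and should give the (Z)-2-methyl-2-enoate, and the weakly basic phosphonate anion should react with the aldehyde far faster than with the methyl ketone.

Step 5
Reactants: 7 methyl (2Z,6E)-2,6-dimethyl-10-oxoundeca-2,6-dienoate
Product: 8 methyl (2Z,6E,10S)-10-hydroxy-2,6-dimethylundeca-2,6-dienoate
Conditions: alcohol dehydrogenase from Rhodococcus ruber (ADH-A), NAD+ (cat.), i-PrOH, phosphate buffer pH 7.5, 30 °C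
Reagents that add atoms: none
Why: Enzymatic ketone reduction: Re-face hydride delivery from NADH to a methyl ketone, the enzyme distinguishing methyl from the long chain, should set the (10S) carbinol, while the enoate and the alkenes are not substrates and 2-propanol recycles the cofactor.

Step 6
Reactants: 9 1-(2,4-dihydroxy-6-methylphenyl)ethan-1-one
Product: 10 1-{2-hydroxy-6-methyl-4-[(triisopropylsilyl)oxy]phenyl}ethan-1-one
Conditions: TIPSCl (1.05 equiv), imidazole, CH2Cl2, 0 °C to rt
Reagents that add atoms: chlorotriisopropylsilane, CC(C)[Si](Cl)(C(C)C)C(C)C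
Why: Chemoselective silylation: the 4-hydroxyl is free and more acidic whereas the 2-hydroxyl is locked in a hydrogen bond to the acetyl carbonyl, so one equivalent of silyl chloride should protect only the 4-position.

Step 7
Reactants: 8 methyl (2Z,6E,10S)-10-hydroxy-2,6-dimethylundeca-2,6-dienoate; 10 4-O-silylated acetophenone
Product: 11 methyl (2Z,6E,10R)-10-{2-acetyl-3-methyl-5-[(triisopropylsilyl)oxy]phenoxy}-2,6-dimethylundeca-2,6-dienoate
Conditions: PPh3, DIAD, toluene, 0 °C to rt
Reagents that add atoms: none
Why: Mitsunobu etherification: the acidic ortho-acyl phenol displaces the alkoxyphosphonium ion of the secondary alcohol by SN2 with inversion, so the (10S) carbinol becomes the (10R) aryl ether.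

Step 8
Reactants: 11 (10R) aryl ether methyl ketone
Product: 13 methyl (2Z,6E,10R)-10-{2-(2-diazoacetyl)-3-methyl-5-[(triisopropylsilyl)oxy]phenoxy}-2,6-dimethylundeca-2,6-dienoate, via trifluoroacetyl ketone 12 (not isolated)
Conditions: LiN(SiMe3)2 (1.1 equiv), THF, −78 °C; CF3CO2CH2CF3; dilute HCl work-up; then MsN3, Et3N, H2O (1 equiv), MeCN, rt
Reagents that add atoms: methanesulfonyl azide, CS(=O)(=O)N=[N+]=[N-] (the two diazo nitrogen atoms of 13); 2,2,2-trifluoroethyl trifluoroacetate, O=C(OCC(F)(F)F)C(F)(F)F (trifluoroacetyl group of 12 only)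
Why: Detrifluoroacetylative (Regitz-type) diazo transfer: kinetic enolisation of the only enolisable ketone position, Claisen trifluoroacetylation to activate the methyl group and diazo transfer with loss of the trifluoroacetyl group should give the terminal diazoketone without hydrolytic or acylating conditions that the ester, the silyl ether and the C10 centre would not tolerate.

Step 9
Reactants: 13 (10R) diazoketone
Product: 14 methyl (2Z,6E)-2,6-dimethyl-9-{(2R)-2,5-dimethyl-4-oxo-7-[(triisopropylsilyl)oxy]-3,4-dihydro-2H-chromen-2-yl}nona-2,6-dienoate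
Conditions: Rh2(OAc)4 (1 mol %), CH2Cl2, 40 °C, slow addition of 13 at high dilution
Reagents that add atoms: none
Why: Rh2(OAc)4 (divalent rhodium) expels N2 from the diazoketone and gives an electrophilic α-oxo rhodium carbenoid at the future C3, which inserts into the tertiary C2–H bond through a concerted, hydride-transfer-like three-centre transition state and releases the catalyst. The closest known reaction type is the dirhodium tetracarboxylate-catalysed 1,6 C–H insertion of 2-alkoxyphenyl diazoketones next to the ether oxygen, which gives chroman-4-ones. Ring B is the only ring closed, as a six-membered ring by 1,6-insertion (C3–C2 bond formation) through a chair-like array C3–C4–C4a–C8a–O1–C2. The single stereocentre C2 is controlled by the substrate: carbenoid C–H insertion proceeds with retention, so the new C2–C3 bond takes the place of the C2–H bond and the (10R) ether centre set in steps 5 and 7 becomes (2R) with its other three substituents untouched. The step needs site selectivity for this C–H bond over oxonium-ylide formation at O1, insertion into the aryl methyl group and cyclopropanation: the C2–H bond is tertiary, α to oxygen and the only activated C–H bond within 1,6 reach, O1 is a poorly nucleophilic aryl ether oxygen on an acyl-bearing ring and carries no allyl or benzyl group prone to shift, the aryl CH3 offers only primary C–H bonds in a strained planar 1,5 geometry, the side-chain C6=C7 alkene could be reached only through a nine-membered ring and the enoate alkene is electron-poor. Slow addition at high dilution suppresses carbene dimerisation.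

Step 10
Reactants: 14 (2R)-chroman-4-one
Product: 15 methyl (2Z,6E)-2,6-dimethyl-9-{(2R)-2,5-dimethyl-4-[2-(4-methylbenzenesulfonyl)hydrazinylidene]-7-[(triisopropylsilyl)oxy]-3,4-dihydro-2H-chromen-2-yl}nona-2,6-dienoate (C=N geometry not defined)
Conditions: TsNHNH2 (1.5 equiv), PPTS (cat.), MeOH, 60 °C
Reagents that add atoms: p-toluenesulfonyl hydrazide, Cc1ccc(cc1)S(=O)(=O)NN
Why: Hydrazone condensation of the aryl ketone under near-neutral conditions, which avoid base-induced retro-oxa-Michael opening of ring B, should leave C2, the enoate and the silyl ether untouched.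

Step 11
Reactants: 15 C4 tosylhydrazone
Product: 17 methyl (2Z,6E)-2,6-dimethyl-9-{(2R)-2,5-dimethyl-7-[(triisopropylsilyl)oxy]-3,4-dihydro-2H-chromen-2-yl}nona-2,6-dienoate, via N-boryl tosylhydrazide 16 (not isolated)
Conditions: catecholborane (2 equiv), CHCl3, 0 °C to rt; then NaOAc·3H2O, reflux
Reagents that add atoms: catecholborane, B1Oc2ccccc2O1 (boryl group of 16 only)
Why: Caglioti-type reductive deoxygenation: catecholborane hydroborates the C=N bond and acetate-induced loss of sulfinate gives a diazene that expels N2 and leaves C4 as CH2 without a C4 cation or strong acid, so the side-chain alkenes, the enoate and C2 should stay intact.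

Step 12
Reactants: 17 silyl-protected (2R)-chroman
Product: 18 methyl (2Z,6E)-9-[(2R)-7-hydroxy-2,5-dimethyl-3,4-dihydro-2H-chromen-2-yl]-2,6-dimethylnona-2,6-dienoate (target)
Conditions: Bu4NF (1.1 equiv), AcOH (1.1 equiv), THF, 0 °C
Reagents that add atoms: none
Why: Fluoride-mediated desilylation of the aryl silyl ether, buffered with acetic acid so that no free phenoxide or basic fluoride attacks the (Z)-enoate, should liberate the 7-hydroxyl and give the target.

**Compound list**
1 | (E)-geranylacetone, (5E)-6,10-dimethylundeca-5,9-dien-2-one | CC(C)=CCC/C(C)=C/CCC(C)=O | starting material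
2 | (5E)-9-bromo-10-hydroxy-6,10-dimethylundec-5-en-2-one (racemic) | CC(C)(O)C(Br)CC/C(C)=C/CCC(C)=O | intermediate
3 | (5E)-8-(3,3-dimethyloxiran-2-yl)-6-methyloct-5-en-2-one (racemic) | CC1(C)OC1CC/C(C)=C/CCC(C)=O | intermediate
4 | (4E)-4-methyl-8-oxonon-4-enal | O=CCC/C(C)=C/CCC(C)=O | intermediate
5 | methyl 2-[bis(2,2,2-trifluoroethoxy)phosphoryl]acetate | COC(=O)CP(=O)(OCC(F)(F)F)OCC(F)(F)F | starting material
6 | methyl 2-[bis(2,2,2-trifluoroethoxy)phosphoryl]propanoate (racemic) | COC(=O)C(C)P(=O)(OCC(F)(F)F)OCC(F)(F)F | intermediate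
7 | methyl (2Z,6E)-2,6-dimethyl-10-oxoundeca-2,6-dienoate | COC(=O)/C(C)=C\CC/C(C)=C/CCC(C)=O | intermediate
8 | methyl (2Z,6E,10S)-10-hydroxy-2,6-dimethylundeca-2,6-dienoate | COC(=O)/C(C)=C\CC/C(C)=C/CC[C@H](C)O | intermediate
9 | 1-(2,4-dihydroxy-6-methylphenyl)ethan-1-one | CC(=O)c1c(C)cc(O)cc1O | starting material
10 | 1-{2-hydroxy-6-methyl-4-[(triisopropylsilyl)oxy]phenyl}ethan-1-one | CC(=O)c1c(C)cc(O[Si](C(C)C)(C(C)C)C(C)C)cc1O | intermediate
11 | methyl (2Z,6E,10R)-10-{2-acetyl-3-methyl-5-[(triisopropylsilyl)oxy]phenoxy}-2,6-dimethylundeca-2,6-dienoate | COC(=O)/C(C)=C\CC/C(C)=C/CC[C@@H](C)Oc1cc(O[Si](C(C)C)(C(C)C)C(C)C)cc(C)c1C(C)=O | intermediate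
12 | methyl (2Z,6E,10R)-2,6-dimethyl-10-{3-methyl-2-(4,4,4-trifluoro-3-oxobutanoyl)-5-[(triisopropylsilyl)oxy]phenoxy}undeca-2,6-dienoate | COC(=O)/C(C)=C\CC/C(C)=C/CC[C@@H](C)Oc1cc(O[Si](C(C)C)(C(C)C)C(C)C)cc(C)c1C(=O)CC(=O)C(F)(F)F | intermediate
13 | methyl (2Z,6E,10R)-10-{2-(2-diazoacetyl)-3-methyl-5-[(triisopropylsilyl)oxy]phenoxy}-2,6-dimethylundeca-2,6-dienoate | COC(=O)/C(C)=C\CC/C(C)=C/CC[C@@H](C)Oc1cc(O[Si](C(C)C)(C(C)C)C(C)C)cc(C)c1C(=O)C=[N+]=[N-] | intermediate
14 | methyl (2Z,6E)-2,6-dimethyl-9-{(2R)-2,5-dimethyl-4-oxo-7-[(triisopropylsilyl)oxy]-3,4-dihydro-2H-chromen-2-yl}nona-2,6-dienoate | COC(=O)/C(C)=C\CC/C(C)=C/CC[C@]1(C)CC(=O)c2c(C)cc(O[Si](C(C)C)(C(C)C)C(C)C)cc2O1 | intermediate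
15 | C4 tosylhydrazone of 14 (C=N geometry not defined) | COC(=O)/C(C)=C\CC/C(C)=C/CC[C@]1(C)CC(=NNS(=O)(=O)c3ccc(C)cc3)c2c(C)cc(O[Si](C(C)C)(C(C)C)C(C)C)cc2O1 | intermediate
16 | N-(1,3,2-benzodioxaborol-2-yl) tosylhydrazide adduct at C4 (C4 epimers) | COC(=O)/C(C)=C\CC/C(C)=C/CC[C@]1(C)CC(N(NS(=O)(=O)c3ccc(C)cc3)B3Oc4ccccc4O3)c2c(C)cc(O[Si](C(C)C)(C(C)C)C(C)C)cc2O1 | intermediate
17 | methyl (2Z,6E)-2,6-dimethyl-9-{(2R)-2,5-dimethyl-7-[(triisopropylsilyl)oxy]-3,4-dihydro-2H-chromen-2-yl}nona-2,6-dienoate | COC(=O)/C(C)=C\CC/C(C)=C/CC[C@]1(C)CCc2c(C)cc(O[Si](C(C)C)(C(C)C)C(C)C)cc2O1 | intermediate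
18 | methyl (2Z,6E)-9-[(2R)-7-hydroxy-2,5-dimethyl-3,4-dihydro-2H-chromen-2-yl]-2,6-dimethylnona-2,6-dienoate | COC(=O)/C(C)=C\CC/C(C)=C/CC[C@]1(C)CCc2c(C)cc(O)cc2O1 | target

**Step count and risks**
Total step count: 12. Longest linear sequence: 10 steps (steps 1, 2, 4, 5, 7, 8, 9, 10, 11, 12, from compound 1).

Steps most likely to fail:

Step 9. The carbenoid may be diverted before it reaches the C2–H bond. O1 could attack it to give a five-membered oxonium ylide that rearranges by a [1,2]-shift of the sec-alkyl group. The hydride-transfer pathway could collapse through oxygen to a cyclic acetal. The carbenoid could insert into the aryl methyl C–H bond or dimerise. A stepwise insertion could also erode the transfer of configuration. The fallback sets out from 10 and 7 and returns at 14. A Kabbe condensation of the two ketones (pyrrolidine, toluene, reflux with removal of water) should give the racemic chromanone F1 by aldol condensation and oxa-Michael closure of ring B. Preparative chromatography on a chiral stationary phase (amylose tris(3,5-dimethylphenylcarbamate)) should then separate 14 from the (2S)-chromanone F2.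

Step 10. Condensation may stall because the C4 carbonyl is deactivated by conjugation with O1 and the 7-siloxy group and shielded by the peri 5-methyl group. Forcing it with acid or base risks retro-oxa-Michael opening of ring B with loss of the C2 configuration, and drift of the (Z)-enoate. The same detour also covers an incomplete hydride transfer in step 11. The fallback sets out from 14 and returns at 17. Reduction with NaBH4 and CeCl3·7H2O in MeOH at −20 °C should give the chroman-4-ol F3 as C4 epimers. Dehydration with the dialkoxydiarylsulfurane Ph2S[OC(CF3)2Ph]2 in CH2Cl2 at 0 °C should give the 2H-chromene F4. Diimide generated from 2-nitrobenzenesulfonyl hydrazide and Et3N at room temperature should then saturate the cis-disubstituted C3=C4 bond in preference to the trisubstituted alkenes and the enoate, giving 17.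

Step 7. The activated secondary alcohol may eliminate to alkenes, or be intercepted by the hydrazide by-product, before the hydrogen-bonded phenol displaces it. The fallback sets out from 8 and 10 and returns at 11. Mesylation of 8 (MsCl, Et3N, CH2Cl2, 0 °C, retention at C10) should give the (10S)-mesylate F5. Its SN2 displacement by the phenoxide of 10 (K2CO3, 18-crown-6, MeCN, 60 °C) should give 11 with the same inversion.

**Further compounds**
F1 | step 9 | racemic methyl (2Z,6E)-2,6-dimethyl-9-{2,5-dimethyl-4-oxo-7-[(triisopropylsilyl)oxy]-3,4-dihydro-2H-chromen-2-yl}nona-2,6-dienoate | COC(=O)/C(C)=C\CC/C(C)=C/CCC1(C)CC(=O)c2c(C)cc(O[Si](C(C)C)(C(C)C)C(C)C)cc2O1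
F2 | step 9 | methyl (2Z,6E)-2,6-dimethyl-9-{(2S)-2,5-dimethyl-4-oxo-7-[(triisopropylsilyl)oxy]-3,4-dihydro-2H-chromen-2-yl}nona-2,6-dienoate | COC(=O)/C(C)=C\CC/C(C)=C/CC[C@@]1(C)CC(=O)c2c(C)cc(O[Si](C(C)C)(C(C)C)C(C)C)cc2O1
F3 | step 10 | methyl (2Z,6E)-9-{(2R)-4-hydroxy-2,5-dimethyl-7-[(triisopropylsilyl)oxy]-3,4-dihydro-2H-chromen-2-yl}-2,6-dimethylnona-2,6-dienoate (C4 epimers) | COC(=O)/C(C)=C\CC/C(C)=C/CC[C@]1(C)CC(O)c2c(C)cc(O[Si](C(C)C)(C(C)C)C(C)C)cc2O1
F4 | step 10 | methyl (2Z,6E)-2,6-dimethyl-9-{(2R)-2,5-dimethyl-7-[(triisopropylsilyl)oxy]-2H-chromen-2-yl}nona-2,6-dienoate | COC(=O)/C(C)=C\CC/C(C)=C/CC[C@]1(C)C=Cc2c(C)cc(O[Si](C(C)C)(C(C)C)C(C)C)cc2O1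
F5 | step 7 | methyl (2Z,6E,10S)-2,6-dimethyl-10-[(methylsulfonyl)oxy]undeca-2,6-dienoate | COC(=O)/C(C)=C\CC/C(C)=C/CC[C@H](C)OS(C)(=O)=O
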